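The earlier runs and the new flask were generated by integration with constants of no real substance.

West, with more coupling partner than south-east, holds less substrate at 4.00 h: 49% against 56%, while side product reads 12% against 11%.

| flask | substrate | coupling partner | remark | time |
|---|---|---|---|---|
| south-east | 0.015 M | 0.021 M | run made earlier |  |
| west | 0.015 M | 0.033 M | run made earlier |  |
| larch | 0.015 M | 0.0150 M |  | 5.0 h |
| oak | 0.015 M | 0.0150 M |  | 8.0 h |

| run | time / h | side product / % | target / % | substrate / % |
|---|---|---|---|---|
| south-east | 0.333 | 3 | 6 | 95 |
| south-east | 0.500 | 1 | 1 | 95 |
| south-east | 0.667 | 5 | 9 | 91 |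
| south-east | 1.00 | 7 | 9 | 84 |
| south-east | 1.50 | 6 | 16 | 77 |
| south-east | 2.50 | 14 | 22 | 72 |
| south-east | 4.00 | 11 | 27 | 56 |
| west | 0.500 | 1 | 5 | 89 |
| west | 1.00 | 5 | 15 | 83 |
| west | 1.50 | 7 | 16 | 76 |
| west | 2.50 | 12 | 24 | 66 |
| west | 3.00 | 8 | 32 | 54 |
| west | 4.00 | 12 | 41 | 49 |

(each reading ± 2 percentage points)

- percent here means substrate units held: one side product counts as two

- which of these there is most of at the end, counted by the substrate in it, larch (target / substrate / side product)
- which of these there is most of at the end, counted by the substrate in it, oak (target / substrate / side product)
- how much there is at the end of the one of these that leads, in percent of the substrate charged: larch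
- how much there is at the end of the one of these that leads, in percent of the substrate charged: oak

So I take two second-order losses of substrate, one with coupling partner and one with itself, and I follow the reciprocal of the fraction of substrate left, minus one, divided by time. Pooled over the last three readings of each run, this is 0.184 h⁻¹ in south-east and 0.253 h⁻¹ in west. A straight line in c(coupling partner) gives 0.150 h⁻¹ at 0.0150 M, the reciprocal rise at equal charges, and the part of it that scales with c(coupling partner), the selectivity for target, is 57.9%.

I therefore expect 57.2% of substrate in larch, which exceeds everything else combined. For oak I expect 45.5%, ahead of target at 31.6%.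

The forecast gives 58% for larch and 45% for oak, and says “Unreacted substrate still leads in both runs”.

Larch holds 58.2% of substrate and oak 45.6%, and substrate leads in larch and in oak.

    substrate + coupling partner ⇌ target (K = 880 M⁻¹, k = 0.0790 M⁻¹ min⁻¹)
    2 substrate → side product (k = 0.0350 M⁻¹ min⁻¹)

At the start of larch, the forward step to target uses substrate 1.1 times as fast as the step to side product. Carried along its line to 0.037 M of coupling partner, the reciprocal rise gives 42.0% of substrate at 5.0 h. That neighbour of larch holds 38.5% of substrate, and target leads there at 48.3%.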